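Read this flask by one frozen rate: the green run is the same flask earlier, and its loss of solid substrate is carried forward here.

- green: solid substrate 0.80 M; gas phase 31 mM (held); the very flask that is asked about, followed so far
- flask: solid substrate 0.80 M; gas phase 31 mM (held); time 15 h

green run (percent of the solid substrate charged)

| time / h | target / % | solid substrate / % |
|---|---|---|
| 0.500 | 0.7 | 98.5 |
| 0.833 | 1.9 | 96.7 |
| 1.50 | 3.5 | 94.8 |
| 3.00 | 6.8 | 89.5 |
| 6.00 | 13.2 | 78.7 |

(each reading ± 0.3 percentage points)

- amount of target at 15 h, in percent of the solid substrate charged
- concentration of dissolved gas in solution at 15 h, in percent of saturation

- given per volume of solution although it is solid: solid substrate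
- at the start none of the gas is dissolved
- the earlier runs were read with a standard deviation of 0.3 percentage points
- candidate steps: gas phase <-> dissolved gas; starting material + dissolved gas -> target; starting material -> side product; solid substrate <-> starting material
- at the start none of the solid substrate is in solution

1. In the green run, the solid substrate falls by 0.0347 /h up to 1.50 h and 0.0358 /h from there to 6.00 h, nearly the same. This reckoning freezes that rate, a steady state.

2. Folded with the time, the green loss gives 0.532, the dissolved fraction: the part of the charge reckoned to have left the solid by the asked time at the frozen rate. It stands below 1, so solid is reckoned to remain.

3. At 6.00 h in the green run, the selectivity for target reads 0.620 of the solid lost, so this reckoning gives 33.0% of target in the flask at the asked time.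

4. One number is not enough: the dissolved fraction gives no value for dissolved gas.

5. The forecast gives 32.3% and 60%, saying of the gas that “these runs barely fix that level”.

6. The flask gives 33.8% and 99.4%, with 45.9% of solid substrate left against the reckoned 46.8%.

    gas phase ⇌ dissolved gas, rate k1*(csat - [dissolved gas]) (kL = 1.60 /min)
    starting material + dissolved gas → target (k = 5.30 /M/min)
    starting material → side product (k = 0.0970 /min)
    solid substrate ⇌ starting material, rate k4*(cs4 - [starting material]) while solid is left; crystals form when [starting material] > cs4 (solubility = 0.180 M, k = 0.00270 /min)

In the flask, dissolved gas returns with a half-life of 0.433 min, far shorter than the 1.2 h of its use by target formation at the asked time.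

7. With 0.20 M of solid substrate and the same frozen rate per volume, the dissolved fraction is 2.13, above 1, so the charge is reckoned to run out and target to stop near 62.0%. That flask gives 62.7% of target, with 0% of solid substrate left.

(The data come from a simulation with constants of no real substance, and the scatter is random.)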